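3 questions stand on one flask, each the ratio of target to isomer of the product at another age, and two chemists dispute them.

| flask | substrate | reagent | free catalyst | remark | time |
|---|---|---|---|---|---|
| birch | 0.29 M | 1.5 equiv | 4.7 mol% | run made earlier |  |
| cedar | 0.43 M | 1.5 equiv | 4.7 mol% | run made earlier |  |
| maple | 0.58 M | 1.5 equiv | 2.4 mol% | run made earlier |  |
| flask | 0.58 M | 1.50 equiv | 4.7 mol% |  | 8.0 d |

| run | time / d | target / % | isomer of the product / % | substrate / % |
|---|---|---|---|---|
| birch | 0.417 | 37.5 | 18.9 | 31.5 |
| birch | 0.833 | 39.2 | 19.8 | 29.6 |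
| birch | 1.25 | 39.7 | 20.9 | 29.6 |
| birch | 2.50 | 38.9 | 19.9 | 29.7 |
| birch | 5.00 | 38.4 | 20.9 | 29.8 |
| cedar | 0.417 | 43.0 | 21.9 | 26.3 |
| cedar | 1.25 | 43.5 | 24.2 | 24.1 |
| cedar | 2.00 | 44.2 | 23.3 | 23.7 |
| cedar | 3.00 | 43.8 | 22.9 | 23.9 |
| cedar | 5.00 | 44.2 | 23.3 | 23.7 |
| maple | 0.417 | 46.3 | 23.6 | 21.2 |
| maple | 0.833 | 46.6 | 24.6 | 21.6 |
| maple | 1.25 | 47.1 | 24.8 | 19.8 |
| maple | 2.50 | 47.0 | 24.9 | 20.1 |
| maple | 5.00 | 46.0 | 24.7 | 20.4 |

(readings scatter by 0.5 percentage points)



1. ratio of target to isomer of the product at 6.0 min
2. ratio of target to isomer of the product at 4.0 h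
3. ratio of target to isomer of the product at 8.0 d

The first chemist pools the last 2 readings of each run into a plateau ratio of 1.89, sees no clear trend with concentration or loading, and holds that thermodynamic control governs the flask at each asked time. The second answers that the earliest reading comes at 0.417 d, that a ratio under kinetic control could have faded before it, and that a clock is wanted. She takes the distance of substrate from its plateau in the birch run as falling exponentially: 70 percentage points at the start has shrunk to 1.7 points at 0.417 d, which reads as 1.86 h, with the scatter of a reading entering under a logarithm. This is no pseudo-first-order law, for reagent is charged at only 1.50 equiv and substrate stops at a plateau, but as a rough assumption of her own she lets the time go inversely with c(substrate) at fixed equivalents, so the flask gets about 0.932 h, her rough half-time of approach, in which the distance to the plateau is taken to halve. Then 6.0 min is 0.107 of a half-time and 4.0 h is 4.29, so she expects the ratio at 6.0 min to come from a flask only 7.17% of the way along, well above the plateau, though she can put no number on it.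

The forecast stands nearer the first chemist, allowing “kinetic selectivity somewhat above the equilibrium ratio”, and gives 2.2, 2.06 and 1.88.

The flask gives 10.7, 2.00 and 1.88.

    substrate + reagent ⇌ target (K = 5.07 L mol⁻¹, k = 1.89 × 10⁻⁴ L mol⁻¹ s⁻¹)
    substrate + reagent ⇌ isomer of the product (K = 2.70 L mol⁻¹, k = 8.23 × 10⁻⁶ L mol⁻¹ s⁻¹)
    target + free catalyst ⇌ isomer of the product + free catalyst, rate k3*[free catalyst]*[target] forward; the back reaction follows from the equilibrium constant (k = 0.0110 L mol⁻¹ s⁻¹)
    substrate ⇌ dormant form (K = 0.380, k = 5.99 × 10⁻⁵ s⁻¹)
    free catalyst → spent catalyst (k = 5.12 × 10⁻⁵ s⁻¹)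

The second chemist wins the early time, where the ratio is higher than the forecast's, and the first keeps the region from 4.0 h onward, where the forecast holds within its margin. At 0.0410 d target is still made 2.58 times faster than it is used up, each step taken net. By 4.0 h the clock leaves 5.11% of the approach to go, while the ratio stands 0.120 above its end value.

In the neighbour flask at 0.35 M the same rough assumption stretches the clock to 1.54 h, leaving 16.6% at 4.0 h, and an excess scaled with that share gives about 2.27. The computed ratio there is 2.19.

The data come from a simulation from invented constants; the scatter is artificial.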